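The 2,3-dihydrobenzofuran core (O1, C2, C3, C3a, C7a) with C9 attached at C3 is treated as a contracted flavanone. C9 is the former carbonyl carbon C4, and the C3–C3a bond arises when the ring A carbon C4a (future C3a), ortho to the O1-bearing carbon, shifts from C4 to the α-carbon. One oxidative operation with trivalent iodine thus makes the five-membered ring, the C3–C3a bond and the C3 stereocentre (trans, relayed from C2), and delivers C9 as a methyl ester. The precursor is an (R)-6-bromo-8-methoxyflavanone whose syringyl ring is deactivated as a mesylate, made by enantioselective arylboronic acid addition to a chromone.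

Key step: step 6

Stereochemical note: the target is the trans-(2R,3S) isomer; the ring-contracted ester has the same spatial arrangement but is (2R,3R), because the C3 descriptor changes with the CIP priorities on reduction.
Assumption: the (S)-configured pyridine-oxazoline ligand is taken to deliver the aryl group to the chromone face that gives the (R)-flavanone, the same facial sense as with cyclic enones; if the sense proved opposite, the (R)-ligand would be used.

Step 1
Reactants: 1 1-(2-hydroxy-3-methoxyphenyl)ethanone
Product: 2 1-(5-bromo-2-hydroxy-3-methoxyphenyl)ethanone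
Conditions: NBS, MeCN, 0 °C to rt
Reagents that add atoms: N-bromosuccinimide, O=C1CCC(=O)N1Br
Why: Electrophilic aromatic bromination in which the phenol OH directs para to C5 (both ortho positions are blocked) and the meta-directing acetyl group reinforces this, so the handle for the later Mizoroki–Heck coupling is placed unambiguously at the outset.

Step 2
Reactants: 2 1-(5-bromo-2-hydroxy-3-methoxyphenyl)ethanone
Product: 4 6-bromo-8-methoxy-4H-chromen-4-one, via enaminone 3 (not isolated)
Conditions: Me2NCH(OMe)2, toluene, 100 °C; evaporate; then conc. HCl, CH2Cl2, 40 °C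
Reagents that add atoms: N,N-dimethylformamide dimethyl acetal, COC(OC)N(C)C
Why: Condensation of the methyl ketone with the amide acetal gives the vinylogous amide, and acid then drives oxa-Michael addition of the phenol with loss of dimethylamine (addition–elimination), a standard chromone synthesis.

Step 3
Reactants: 5 4-bromo-2,6-dimethoxyphenol
Product: 6 4-bromo-2,6-dimethoxyphenyl methanesulfonate
Conditions: MsCl, Et3N, CH2Cl2, 0 °C
Reagents that add atoms: methanesulfonyl chloride, CS(=O)(=O)Cl
Why: O-Sulfonylation of the phenol, the mesylate being preferred to an ester or ether because it withstands palladium catalysis, acid and hydride and is a weak π-donor that keeps the syringyl ring from migrating or being oxidised in step 6.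

Step 4
Reactants: 6 4-bromo-2,6-dimethoxyphenyl methanesulfonate
Product: 7 [3,5-dimethoxy-4-(methanesulfonyloxy)phenyl]boronic acid
Conditions: B2(OH)4, chloro(2-dicyclohexylphosphino-2′,4′,6′-triisopropylbiphenyl)[2-(2′-aminobiphenyl)]palladium (C45H59ClNPPd, second-generation XPhos palladacycle, 1 mol%), XPhos (2 mol%), KOAc, EtOH, 80 °C; dilute aq. HCl work-up
Reagents that add atoms: tetrahydroxydiboron, OB(O)B(O)O
Why: Miyaura-type borylation of the unhindered C–Br bond with tetrahydroxydiboron gives the free boronic acid directly, the hindered electron-rich aryl mesylate being inert to oxidative addition under these conditions.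

Step 5
Reactants: 4 6-bromo-8-methoxy-4H-chromen-4-one; 7 [3,5-dimethoxy-4-(methanesulfonyloxy)phenyl]boronic acid
Product: 8 (R)-6-bromo-8-methoxy-2-[3,5-dimethoxy-4-(methanesulfonyloxy)phenyl]chroman-4-one
Conditions: Pd(OCOCF3)2 (5 mol%), (S)-4-tert-butyl-2-(pyridin-2-yl)-4,5-dihydrooxazole (6 mol%), NH4PF6 (30 mol%), H2O (5 equiv), ClCH2CH2Cl, 60 °C, under air
Reagents that add atoms: none
Why: Enantioselective conjugate addition of an arylboronic acid (Hayashi–Miyaura type, run in the divalent palladium manifold), in which transmetalation gives a cationic arylpalladium–ligand complex whose tert-butyl group blocks one face of the bound chromone, carbopalladation places the aryl group on C2 from the face that gives the (R)-flavanone, and protonolysis of the palladium enolate releases the ketone without touching the C–Br bond; the product can be recrystallised to raise its enantiopurity if needed.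

Step 6
Reactants: 8 (R)-6-bromo-8-methoxy-2-[3,5-dimethoxy-4-(methanesulfonyloxy)phenyl]chroman-4-one
Product: 11 methyl (2R,3R)-5-bromo-2-[3,5-dimethoxy-4-(methanesulfonyloxy)phenyl]-7-methoxy-2,3-dihydro-1-benzofuran-3-carboxylate, via methyl enol ether 9 (not isolated), via iodanyl ketal 10 (not isolated)
Conditions: PhI(OAc)2 (1.3 equiv), conc. H2SO4 (2 equiv), HC(OMe)3, 0 °C to rt
Reagents that add atoms: trimethyl orthoformate, COC(OC)OC
Why: Acid and orthoformate turn the ketone into methyl enol ether 9, PhI(OAc)2 adds to C3 on the face away from the equatorial C2 aryl group while methanol caps C4, and in the diequatorial conformer of ketal 10 the C3–I bond lies antiperiplanar to C4–C4a, so the ring A carbon C4a shifts to C3 with inversion as iodobenzene departs and the remaining dimethoxycarbenium centre collapses to the methyl ester. The closest known reaction type is the oxidative 1,2-aryl shift of aryl ketone enol ethers with trivalent iodine or Tl(NO3)3 in orthoformate, which is established for the contraction of flavanones to trans-2-aryl-2,3-dihydrobenzofuran-3-carboxylates. The dihydrofuran ring is not closed end to end but arises by contraction of the pyranone: the C3–C3a bond forms through a bridged phenonium-like transition state (formally a 3-exo-tet displacement at C3) while O1–C2 and C2–C3 are carried over intact. The new stereocentre C3 is controlled by C2, since anti iodination followed by inversion places the ester trans to the aryl group to give (2R,3R), and this is also the thermodynamic isomer because C3–H is α to the ester. The step needs ring A migration to win over migration of the syringyl ring (isoflavone formation) and over dehydrogenation (flavone formation); this is secured by O1 ortho to the migrating carbon, by the mesylate that makes the syringyl ring a poor migrating group and inert to the oxidant, and by the equatorial aryl group being gauche rather than anti to the leaving group. C2 is never ionised, so the enantiopurity set in step 5 should be carried through.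

Step 7
Reactants: 11 methyl (2R,3R)-5-bromo-2-[3,5-dimethoxy-4-(methanesulfonyloxy)phenyl]-7-methoxy-2,3-dihydro-1-benzofuran-3-carboxylate
Product: 12 4-[(2R,3S)-5-bromo-3-(hydroxymethyl)-7-methoxy-2,3-dihydro-1-benzofuran-2-yl]-2,6-dimethoxyphenyl methanesulfonate
Conditions: i-Bu2AlH (3 equiv), CH2Cl2, −78 to 0 °C; aq. potassium sodium tartrate
Reagents that add atoms: none
Why: Hydride reduction of the ester to the primary alcohol under non-basic, low-temperature conditions that leave the aryl bromide and the mesylate alone and cannot epimerise C3 or open the ring by β-elimination, and removing the acidic C3–H here makes the later basic steps safe while both stereocentres stay as they are.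

Step 8
Reactants: 13 3,5-dihydroxybenzaldehyde
Product: 14 3,5-bis(tert-butyldimethylsilyloxy)benzaldehyde
Conditions: TBSCl, imidazole, DMF, rt
Reagents that add atoms: tert-butyldimethylsilyl chloride, CC(C)(C)[Si](C)(C)Cl
Why: Silylation of both phenols gives ethers that survive the ylide and the Mizoroki–Heck conditions and come off under mild base or fluoride at the end.

Step 9
Reactants: 14 3,5-bis(tert-butyldimethylsilyloxy)benzaldehyde
Product: 15 3,5-bis(tert-butyldimethylsilyloxy)styrene
Conditions: Ph3PCH3Br, n-BuLi, THF, 0 °C; then 14, 0 °C to rt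
Reagents that add atoms: methyltriphenylphosphonium bromide, C[P+](c1ccccc1)(c1ccccc1)c1ccccc1.[Br-]
Why: Wittig methylenation of the aromatic aldehyde with the preformed non-stabilised ylide gives the terminal styrene.

Step 10
Reactants: 12 4-[(2R,3S)-5-bromo-3-(hydroxymethyl)-7-methoxy-2,3-dihydro-1-benzofuran-2-yl]-2,6-dimethoxyphenyl methanesulfonate; 15 3,5-bis(tert-butyldimethylsilyloxy)styrene
Product: 16 4-[(2R,3S)-5-[(E)-2-[3,5-bis(tert-butyldimethylsilyloxy)phenyl]ethenyl]-3-(hydroxymethyl)-7-methoxy-2,3-dihydro-1-benzofuran-2-yl]-2,6-dimethoxyphenyl methanesulfonate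
Conditions: Pd2(dba)3 (2.5 mol%), [HP(t-Bu)3]BF4 (10 mol%), Cy2NMe (1.5 equiv), 1,4-dioxane, 60 °C
Reagents that add atoms: none
Why: Mizoroki–Heck reaction in which zerovalent palladium carrying the bulky, electron-rich P(t-Bu)3 adds to the electron-rich aryl bromide at moderate temperature, insertion at the unsubstituted styrene carbon and syn β-hydride elimination give the (E)-stilbene, and the free alcohol, the silyl ethers and the unreactive aryl mesylate are tolerated by the amine base.

Step 11
Reactants: 16 4-[(2R,3S)-5-[(E)-2-[3,5-bis(tert-butyldimethylsilyloxy)phenyl]ethenyl]-3-(hydroxymethyl)-7-methoxy-2,3-dihydro-1-benzofuran-2-yl]-2,6-dimethoxyphenyl methanesulfonate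
Product: 18 gnetucleistol F, via bis-silyl phenol 17 (not isolated)
Conditions: LiN(i-Pr)2 (5 equiv), THF, −78 to 0 °C; then MeOH, rt, argon; aq. NH4Cl
Reagents that add atoms: none
Why: Base-mediated demesylation by an E1cB pathway (LiN(i-Pr)2 deprotonates the S-methyl group and the aryloxide leaves as sulfene forms and is trapped by the amide), which works at low temperature despite the two flanking methoxy groups, followed in the same flask by methanolysis of the two aryl silyl ethers with the LiOMe formed on adding methanol, with no stereocentre involved and the low temperature disfavouring ring opening through a quinone methide.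

Compound list
1 | 1-(2-hydroxy-3-methoxyphenyl)ethanone | CC(=O)c1cccc(OC)c1O | starting material
2 | 1-(5-bromo-2-hydroxy-3-methoxyphenyl)ethanone | CC(=O)c1cc(Br)cc(OC)c1O | intermediate
3 | (E)-1-(5-bromo-2-hydroxy-3-methoxyphenyl)-3-(dimethylamino)prop-2-en-1-one (enaminone) | CN(C)/C=C/C(=O)c1cc(Br)cc(OC)c1O | intermediate
4 | 6-bromo-8-methoxy-4H-chromen-4-one | COc1cc(Br)cc2c(=O)ccoc12 | intermediate
5 | 4-bromo-2,6-dimethoxyphenol | COc1cc(Br)cc(OC)c1O | starting material
6 | 4-bromo-2,6-dimethoxyphenyl methanesulfonate | COc1cc(Br)cc(OC)c1OS(C)(=O)=O | intermediate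
7 | [3,5-dimethoxy-4-(methanesulfonyloxy)phenyl]boronic acid | COc1cc(B(O)O)cc(OC)c1OS(C)(=O)=O | intermediate
8 | (R)-6-bromo-8-methoxy-2-[3,5-dimethoxy-4-(methanesulfonyloxy)phenyl]chroman-4-one | COc1cc([C@@H]2Oc3c(OC)cc(Br)cc3C(=O)C2)cc(OC)c1OS(C)(=O)=O | intermediate
9 | methyl enol ether of 8: 6-bromo-4,8-dimethoxy-2-[3,5-dimethoxy-4-(methanesulfonyloxy)phenyl]-2H-chromene, C2 configuration as in 8 | COc1cc([C@@H]2Oc3c(OC)cc(Br)cc3C(OC)=C2)cc(OC)c1OS(C)(=O)=O | intermediate
10 | iodanyl ketal: 3-[acetoxy(phenyl)iodanyl]-6-bromo-4,4,8-trimethoxy-2-[3,5-dimethoxy-4-(methanesulfonyloxy)phenyl]chromane, iodanyl group trans to the C2 aryl group | COc1cc([C@@H]2Oc3c(OC)cc(Br)cc3C(OC)(OC)[C@H]2[I](OC(C)=O)c4ccccc4)cc(OC)c1OS(C)(=O)=O | intermediate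
11 | methyl (2R,3R)-5-bromo-2-[3,5-dimethoxy-4-(methanesulfonyloxy)phenyl]-7-methoxy-2,3-dihydro-1-benzofuran-3-carboxylate (trans) | COc1cc([C@@H]2Oc3c(OC)cc(Br)cc3[C@H]2C(=O)OC)cc(OC)c1OS(C)(=O)=O | intermediate
12 | 4-[(2R,3S)-5-bromo-3-(hydroxymethyl)-7-methoxy-2,3-dihydro-1-benzofuran-2-yl]-2,6-dimethoxyphenyl methanesulfonate (trans) | COc1cc([C@@H]2Oc3c(OC)cc(Br)cc3[C@H]2CO)cc(OC)c1OS(C)(=O)=O | intermediate
13 | 3,5-dihydroxybenzaldehyde | O=Cc1cc(O)cc(O)c1 | starting material
14 | 3,5-bis(tert-butyldimethylsilyloxy)benzaldehyde | CC(C)(C)[Si](C)(C)Oc1cc(C=O)cc(O[Si](C)(C)C(C)(C)C)c1 | intermediate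
15 | 3,5-bis(tert-butyldimethylsilyloxy)styrene | C=Cc1cc(O[Si](C)(C)C(C)(C)C)cc(O[Si](C)(C)C(C)(C)C)c1 | intermediate
16 | 4-[(2R,3S)-5-[(E)-2-[3,5-bis(tert-butyldimethylsilyloxy)phenyl]ethenyl]-3-(hydroxymethyl)-7-methoxy-2,3-dihydro-1-benzofuran-2-yl]-2,6-dimethoxyphenyl methanesulfonate | COc1cc([C@@H]2Oc3c(OC)cc(/C=C/c4cc(O[Si](C)(C)C(C)(C)C)cc(O[Si](C)(C)C(C)(C)C)c4)cc3[C@H]2CO)cc(OC)c1OS(C)(=O)=O | intermediate
17 | 4-[(2R,3S)-5-[(E)-2-[3,5-bis(tert-butyldimethylsilyloxy)phenyl]ethenyl]-3-(hydroxymethyl)-7-methoxy-2,3-dihydro-1-benzofuran-2-yl]-2,6-dimethoxyphenol (bis-silyl phenol, present as its lithium salt) | COc1cc([C@@H]2Oc3c(OC)cc(/C=C/c4cc(O[Si](C)(C)C(C)(C)C)cc(O[Si](C)(C)C(C)(C)C)c4)cc3[C@H]2CO)cc(OC)c1O | intermediate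
18 | gnetucleistol F, 5-[(E)-2-[(2R,3S)-2-(4-hydroxy-3,5-dimethoxyphenyl)-3-(hydroxymethyl)-7-methoxy-2,3-dihydro-1-benzofuran-5-yl]ethenyl]benzene-1,3-diol | COc1cc([C@@H]2Oc3c(OC)cc(/C=C/c4cc(O)cc(O)c4)cc3[C@H]2CO)cc(OC)c1O | target

Total step count: 11.
Longest linear sequence: 7 steps (steps 3, 4, 5, 6, 7, 10, 11 from 5; equally steps 1, 2, 5, 6, 7, 10, 11 from 1).

Steps most likely to fail

Step 6. What may go wrong: migration of the syringyl ring instead of ring A, dehydrogenation to the flavone, or oxidative attack on the electron-rich rings, so that little ring-contracted ester forms. The fallback sets out from 8 and returns at 11, and contracts the ring by a Wolff rearrangement instead of an oxidative shift. Trifluoroacetylation of the lithium enolate of 8 (LiN(SiMe3)2, CF3CO2CH2CF3, THF, −78 °C) would give the 3-trifluoroacetylflavanone F1. Regitz-type deacylative diazo transfer (MsN3, Et3N, H2O, MeCN, rt) would give the 3-diazoflavanone F2. Irradiation at 365 nm in MeOH would expel nitrogen and shift the same ring A carbon to C3. The ring-contracted ketene F3 would be trapped by methanol as a mixture of 11 and its cis isomer, the cis ester F4. Catalytic DBU in CH2Cl2 would then equilibrate F4 to the trans ester 11 by epimerisation at C3.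

Step 5. What may go wrong: slow carbopalladation of the 8-methoxychromone so that protodeboronation of 7 takes over, or insufficient facial discrimination. The fallback sets out from 2 and returns at 8, and builds the flavanone by aldol chemistry followed by resolution. Commercial syringaldehyde would be mesylated (MsCl, Et3N, CH2Cl2) to 3,5-dimethoxy-4-(methanesulfonyloxy)benzaldehyde F5. Claisen–Schmidt condensation of 2 with F5 (pyrrolidine, MeOH, 60 °C) would give the 2′-hydroxychalcone F6. Oxa-Michael closure (NaOAc, EtOH, reflux) would give the racemic flavanone F7. Kinetic resolution by asymmetric transfer hydrogenation (RuCl[(R,R)-TsDPEN](p-cymene) or its enantiomer, whichever reduces the (S)-ketone faster, HCO2H/Et3N, rt) would convert the unwanted enantiomer into the cis-(2S,4S)-flavan-4-ol F8 and leave (R)-8, which is separated by chromatography.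

Step 11. What may go wrong: capture of the sulfene by the C9 alkoxide, incomplete demesylation or desilylation, or base-induced opening of the dihydrofuran through a quinone methide once the phenoxide is free. The fallback sets out from 12 and returns at 17, and changes the order of events so that the sulfonate is removed before the stilbene is present and the last operation is a fluoride desilylation. Hydrolysis of 12 (KOH, MeOH/H2O, 60 °C, argon) would give the bromo phenol F9. Mizoroki–Heck coupling of F9 with 15 under the conditions of step 10 would give 17, isolated in this variant. Bu4NF buffered with AcOH in THF at 0 °C would then release 18.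

Further compounds
F1 | step 6 | 3-trifluoroacetyl derivative of 8 (C3 epimers and enol form) | COc1cc([C@@H]2Oc3c(OC)cc(Br)cc3C(=O)C2C(=O)C(F)(F)F)cc(OC)c1OS(C)(=O)=O
F2 | step 6 | 3-diazo derivative of 8 (C2 arrangement unchanged) | COc1cc([C@@H]2Oc3c(OC)cc(Br)cc3C(=O)C2=[N+]=[N-])cc(OC)c1OS(C)(=O)=O
F3 | step 6 | ring-contracted ketene, 5-bromo-7-methoxy-2-[3,5-dimethoxy-4-(methanesulfonyloxy)phenyl]-3-(oxomethylidene)-2,3-dihydro-1-benzofuran | COc1cc([C@@H]2Oc3c(OC)cc(Br)cc3C2=C=O)cc(OC)c1OS(C)(=O)=O
F4 | step 6 | methyl (2R,3S)-5-bromo-2-[3,5-dimethoxy-4-(methanesulfonyloxy)phenyl]-7-methoxy-2,3-dihydro-1-benzofuran-3-carboxylate (cis ester) | COc1cc([C@@H]2Oc3c(OC)cc(Br)cc3[C@@H]2C(=O)OC)cc(OC)c1OS(C)(=O)=O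
F5 | step 5 | 3,5-dimethoxy-4-(methanesulfonyloxy)benzaldehyde | COc1cc(C=O)cc(OC)c1OS(C)(=O)=O
F6 | step 5 | (E)-1-(5-bromo-2-hydroxy-3-methoxyphenyl)-3-[3,5-dimethoxy-4-(methanesulfonyloxy)phenyl]prop-2-en-1-one (2′-hydroxychalcone) | COc1cc(/C=C/C(=O)c2cc(Br)cc(OC)c2O)cc(OC)c1OS(C)(=O)=O
F7 | step 5 | racemic 6-bromo-8-methoxy-2-[3,5-dimethoxy-4-(methanesulfonyloxy)phenyl]chroman-4-one | COc1cc(C2Oc3c(OC)cc(Br)cc3C(=O)C2)cc(OC)c1OS(C)(=O)=O
F8 | step 5 | (2S,4S)-6-bromo-8-methoxy-2-[3,5-dimethoxy-4-(methanesulfonyloxy)phenyl]chroman-4-ol (cis-flavan-4-ol) | COc1cc([C@H]2Oc3c(OC)cc(Br)cc3[C@@H](O)C2)cc(OC)c1OS(C)(=O)=O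
F9 | step 11 | 4-[(2R,3S)-5-bromo-3-(hydroxymethyl)-7-methoxy-2,3-dihydro-1-benzofuran-2-yl]-2,6-dimethoxyphenol | COc1cc([C@@H]2Oc3c(OC)cc(Br)cc3[C@H]2CO)cc(OC)c1O
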